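**Retrosynthetic overview**

1. The target is a 21-membered lactam (C1 to C17, arene carbons C18, C23 and C22, and N). Its saturated C16–C17 bridge joins arene carbon C18 to C15 of the Z C14=C15 alkene. This macrocycle, the only ring made in the route, is closed last at C15–C16 by B-alkyl Suzuki coupling of the 9-BBN adduct of a C18 vinyl group with a Z C15 iodide; global desilylation follows.
2. The seco compound 33 comes from N–C1 amide formation between vinylaniline 28 (from 2-hydroxy-5-methoxy-3-nitrobenzaldehyde) and triene acid 31.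
3. Acid 31 comes from a C8=C9 Julia–Kocienski olefination of C9 sulfone 14 with dienal ester 22. C3 of 22 is taken from (R)-malate; C4 to C8 are added by two Wittig homologations.
4. Sulfone 14 comes from the Z iodoenal of prop-2-yn-1-ol by Evans syn aldol (C12, C13), Claisen extension to C9 and 1,3-anti reduction (C11).

Key step: step 26

Assumption: dimethyl (R)-malate (the diester of (R)-malic acid), 2-hydroxy-5-methoxy-3-nitrobenzaldehyde and (S)-4-benzyl-3-propanoyloxazolidin-2-one are taken as purchasable materials. Chain numbering runs from the amide carbonyl C1. TBS is tert-butyldimethylsilyl and TIPS is triisopropylsilyl.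

**West fragment (C9 to C15)**

Step 1
Reactants: 1 prop-2-yn-1-ol
Product: 3 (Z)-3-iodo-2-methylprop-2-en-1-ol, via cyclic alkenylmagnesium alkoxide 2 (not isolated)
Conditions: MeMgBr (2.5 equiv), CuI (10 mol %), THF, −10 °C to rt; then I2, −78 to 0 °C; aq NH4Cl, Na2S2O3
Reagents that add atoms: methylmagnesium bromide, C[Mg]Br; iodine, II
Why: Copper-catalysed anti-carbomagnesiation of the propargylic magnesium alkoxide puts methyl on the internal carbon and magnesium on the terminal carbon cis to CH2O in a five-membered chelate, and iodinolysis with retention should give the Z iodide that later becomes C14=C15.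

Step 2
Reactants: 3 (Z)-3-iodo-2-methylprop-2-en-1-ol
Product: 4 (Z)-3-iodo-2-methylprop-2-enal
Conditions: activated MnO2 (excess), CH2Cl2, rt, dark; filtered and used at once as a solution
Reagents that add atoms: none
Why: Neutral heterogeneous allylic oxidation should give the enal without Z to E isomerisation, provided light and acid are excluded and the volatile aldehyde is not stored.

Step 3
Reactants: 5 (S)-4-benzyl-3-propanoyloxazolidin-2-one; 4 (Z)-3-iodo-2-methylprop-2-enal
Product: 7 (S)-4-benzyl-3-[(2S,3S,Z)-3-hydroxy-5-iodo-2,4-dimethylpent-4-enoyl]oxazolidin-2-one, via Z dibutylboron enolate 6 (not isolated)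
Conditions: Bu2BOTf, Et3N, CH2Cl2, −78 to 0 °C; then 4, −78 to 0 °C; pH 7 buffer, MeOH, 30% H2O2, 0 °C
Reagents that add atoms: none
Why: Evans syn aldol through the Z boron enolate and a Zimmerman–Traxler chair, with the (S)-benzyl auxiliary blocking one enolate face, should set the C12 methyl and C13 hydroxyl centers in the 12,13-syn sense required (2S,3S in the adduct).

Step 4
Reactants: 7 (S)-4-benzyl-3-[(2S,3S,Z)-3-hydroxy-5-iodo-2,4-dimethylpent-4-enoyl]oxazolidin-2-one
Product: 8 (2S,3S,Z)-3-hydroxy-5-iodo-N-methoxy-N,2,4-trimethylpent-4-enamide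
Conditions: MeNHOMe·HCl, AlMe3, CH2Cl2, −20 to 0 °C; aq KNaC4H4O6
Reagents that add atoms: N,O-dimethylhydroxylamine hydrochloride, CNOC.Cl
Why: Aluminum amide transamination (Weinreb amidation) of the β-hydroxy imide is assisted by the free hydroxyl and should release the auxiliary without epimerisation at C12.

Step 5
Reactants: 8 (2S,3S,Z)-3-hydroxy-5-iodo-N-methoxy-N,2,4-trimethylpent-4-enamide
Product: 9 ethyl (4S,5S,Z)-5-hydroxy-7-iodo-4,6-dimethyl-3-oxohept-6-enoate
Conditions: EtOAc, LiN(iPr)2 (4 equiv each), THF, −78 °C; then 8, −78 to −40 °C; aq NH4Cl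
Reagents that add atoms: ethyl acetate, CCOC(C)=O
Why: In this crossed Claisen acylation the Weinreb amide stops at the chelated tetrahedral adduct, so the β-keto ester carrying C10 and C9 appears only on quench, and the alkenyl iodide tolerates an ester enolate.

Step 6
Reactants: 9 ethyl (4S,5S,Z)-5-hydroxy-7-iodo-4,6-dimethyl-3-oxohept-6-enoate
Product: 10 ethyl (3R,4R,5S,Z)-3,5-dihydroxy-7-iodo-4,6-dimethylhept-6-enoate
Conditions: Me4NBH(OAc)3, MeCN/AcOH 1:1, −30 °C; aq KNaC4H4O6
Reagents that add atoms: none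
Why: Evans–Saksena reduction delivers hydride intramolecularly from the C13 alkoxyborohydride through a chair transition state and should give the 1,3-anti diol, setting C11 as R whatever the α-methyl configuration.

Step 7
Reactants: 10 ethyl (3R,4R,5S,Z)-3,5-dihydroxy-7-iodo-4,6-dimethylhept-6-enoate
Product: 11 ethyl (3R,4R,5S,Z)-3,5-bis(tert-butyldimethylsilyloxy)-7-iodo-4,6-dimethylhept-6-enoate
Conditions: TBSOTf (2.5 equiv), 2,6-lutidine, CH2Cl2, −78 to 0 °C
Reagents that add atoms: tert-butyldimethylsilyl triflate, CC(C)(C)[Si](C)(C)OS(=O)(=O)C(F)(F)F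
Why: The silyl triflate with a hindered pyridine base silylates both secondary alcohols, including the hindered allylic C13 hydroxyl, under non-nucleophilic conditions.

Step 8
Reactants: 11 ethyl (3R,4R,5S,Z)-3,5-bis(tert-butyldimethylsilyloxy)-7-iodo-4,6-dimethylhept-6-enoate
Product: 12 (3R,4R,5S,Z)-3,5-bis(tert-butyldimethylsilyloxy)-7-iodo-4,6-dimethylhept-6-en-1-ol
Conditions: iBu2AlH (2.5 equiv), CH2Cl2, −78 to 0 °C; aq KNaC4H4O6
Reagents that add atoms: none
Why: Excess aluminum hydride reduces the ester fully to the C9 primary alcohol and leaves the alkenyl iodide and silyl ethers intact.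

Step 9
Reactants: 12 (3R,4R,5S,Z)-3,5-bis(tert-butyldimethylsilyloxy)-7-iodo-4,6-dimethylhept-6-en-1-ol
Product: 13 5-{[(3R,4R,5S,Z)-3,5-bis(tert-butyldimethylsilyloxy)-7-iodo-4,6-dimethylhept-6-en-1-yl]sulfanyl}-1-phenyl-1H-tetrazole
Conditions: 1-phenyl-1H-tetrazole-5-thiol, PPh3, diisopropyl azodicarboxylate, THF, 0 °C to rt
Reagents that add atoms: 1-phenyl-1H-tetrazole-5-thiol, Sc1nnnn1-c1ccccc1
Why: Mitsunobu thioetherification of an unhindered primary alcohol with the acidic heteroaryl thiol is reliable and neutral.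

Step 10
Reactants: 13 5-{[(3R,4R,5S,Z)-3,5-bis(tert-butyldimethylsilyloxy)-7-iodo-4,6-dimethylhept-6-en-1-yl]sulfanyl}-1-phenyl-1H-tetrazole
Product: 14 5-{[(3R,4R,5S,Z)-3,5-bis(tert-butyldimethylsilyloxy)-7-iodo-4,6-dimethylhept-6-en-1-yl]sulfonyl}-1-phenyl-1H-tetrazole
Conditions: (NH4)6Mo7O24·4H2O (cat.), 30% H2O2, EtOH, 0 °C to rt
Reagents that add atoms: hydrogen peroxide, OO
Why: Molybdate-catalysed peroxide oxidation takes the sulfide to the sulfone, and the electron-poor trisubstituted iodoalkene should not be epoxidised.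

**East fragment (C1 to C8)**

Step 11
Reactants: 15 dimethyl (R)-malate
Product: 16 methyl (R)-3,4-dihydroxybutanoate
Conditions: BH3·SMe2 (1.05 equiv), NaBH4 (5 mol %), THF, 0 °C to rt; MeOH quench
Reagents that add atoms: none
Why: Hydroxyl-directed borane reduction proceeds through the cyclic alkoxyborane and reduces only the ester next to the free hydroxyl, so the stereocenter (future C3, R) is untouched.

Step 12
Reactants: 16 methyl (R)-3,4-dihydroxybutanoate
Product: 17 methyl (R)-4-(tert-butyldimethylsilyloxy)-3-hydroxybutanoate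
Conditions: TBSCl (1.05 equiv), imidazole, CH2Cl2, 0 °C
Reagents that add atoms: tert-butyldimethylsilyl chloride, CC(C)(C)[Si](C)(C)Cl
Why: Silylation favours the primary over the secondary hydroxyl on steric grounds.

Step 13
Reactants: 17 methyl (R)-4-(tert-butyldimethylsilyloxy)-3-hydroxybutanoate
Product: 18 methyl (R)-4-(tert-butyldimethylsilyloxy)-3-methoxybutanoate
Conditions: Me3OBF4, 1,8-bis(dimethylamino)naphthalene, CH2Cl2, rt
Reagents that add atoms: trimethyloxonium tetrafluoroborate, C[O+](C)C.F[B-](F)(F)F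
Why: Meerwein-salt O-methylation with a non-nucleophilic amine avoids the alkoxide that would trigger retro-aldol or β-elimination in a β-hydroxy ester.

Step 14
Reactants: 18 methyl (R)-4-(tert-butyldimethylsilyloxy)-3-methoxybutanoate
Product: 19 methyl (R)-4-hydroxy-3-methoxybutanoate
Conditions: HF·pyridine, pyridine, THF, 0 °C; used crude at once
Reagents that add atoms: none
Why: Buffered fluoride desilylation frees the primary alcohol under conditions mild enough to limit lactonisation of the γ-hydroxy ester before oxidation.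

Step 15
Reactants: 19 methyl (R)-4-hydroxy-3-methoxybutanoate
Product: 20 methyl (R)-3-methoxy-4-oxobutanoate
Conditions: Dess–Martin periodinane, CH2Cl2, 0 °C to rt; used at once
Reagents that add atoms: none
Why: Dess–Martin oxidation is nearly neutral and should give the α-methoxy aldehyde (C4) without epimerisation at C3.

Step 16
Reactants: 20 methyl (R)-3-methoxy-4-oxobutanoate
Product: 21 methyl (3R,4E)-3-methoxy-6-oxohex-4-enoate
Conditions: Ph3P=CHCHO (1.1 equiv), CH2Cl2, rt
Reagents that add atoms: (triphenylphosphoranylidene)acetaldehyde, O=CC=P(c1ccccc1)(c1ccccc1)c1ccccc1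
Why: Wittig reaction with the formyl-stabilised ylide gives the E enal (C4=C5), and the conjugated product is less electrophilic than the saturated aldehyde, so homologation should stop after one unit.

Step 17
Reactants: 21 methyl (3R,4E)-3-methoxy-6-oxohex-4-enoate
Product: 22 methyl (3R,4E,6E)-3-methoxy-8-oxoocta-4,6-dienoate
Conditions: Ph3P=CHCHO (1.2 equiv), toluene, 80 °C, stopped before full conversion
Reagents that add atoms: (triphenylphosphoranylidene)acetaldehyde, O=CC=P(c1ccccc1)(c1ccccc1)c1ccccc1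
Why: A second stabilised-ylide Wittig homologation installs the E C6=C7 alkene, with limited ylide and monitored conversion holding back trienal formation.

**Arene fragment (C16 to C23 and N)**

Step 18
Reactants: 23 2-hydroxy-5-methoxy-3-nitrobenzaldehyde
Product: 24 2,5-dihydroxy-3-nitrobenzaldehyde
Conditions: BBr3 (3 equiv), CH2Cl2, −78 °C to rt; H2O
Reagents that add atoms: none
Why: Lewis-acid demethylation, in which bromide attacks the O-methyl of the boron-complexed aryl ether, exchanges the unremovable methyl ether for a free phenol at a stage where the ring is deactivated toward oxidation.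

Step 19
Reactants: 24 2,5-dihydroxy-3-nitrobenzaldehyde
Product: 25 2-hydroxy-3-nitro-5-(triisopropylsilyloxy)benzaldehyde
Conditions: TIPSCl (1.1 equiv), imidazole, DMF, 0 °C
Reagents that add atoms: triisopropylsilyl chloride, CC(C)[Si](Cl)(C(C)C)C(C)C
Why: The 2-hydroxyl is hindered, chelated and strongly acidic between the formyl and nitro groups and its silyl ether would be labile, so silylation should settle on the 5-hydroxyl.

Step 20
Reactants: 25 2-hydroxy-3-nitro-5-(triisopropylsilyloxy)benzaldehyde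
Product: 26 2-ethenyl-6-nitro-4-(triisopropylsilyloxy)phenol
Conditions: MePPh3Br (2.6 equiv), KOtBu (2.5 equiv), THF, 0 °C; then 25, 0 °C to rt
Reagents that add atoms: methyltriphenylphosphonium bromide, C[P+](c1ccccc1)(c1ccccc1)c1ccccc1.[Br-]
Why: In this Wittig methylenation the first equivalent of ylide forms the nitrophenoxide and the second converts the formyl group into the vinyl group that supplies C17 and C16.

Step 21
Reactants: 26 2-ethenyl-6-nitro-4-(triisopropylsilyloxy)phenol
Product: 27 1-ethenyl-3-nitro-2,5-bis(triisopropylsilyloxy)benzene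
Conditions: TIPSOTf, 2,6-lutidine, CH2Cl2, 0 °C; used without storage
Reagents that add atoms: triisopropylsilyl triflate, CC(C)[Si](OS(=O)(=O)C(F)(F)F)(C(C)C)C(C)C
Why: The reactive silyl triflate silylates the weakly nucleophilic nitrophenol, and the activated ether is carried straight into reduction, after which the electron-rich ring makes it robust.

Step 22
Reactants: 27 1-ethenyl-3-nitro-2,5-bis(triisopropylsilyloxy)benzene
Product: 28 3-ethenyl-2,5-bis(triisopropylsilyloxy)aniline
Conditions: Zn dust, AcOH, CH2Cl2, 0 °C to rt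
Reagents that add atoms: none
Why: Dissolving-metal reduction with zinc in acetic acid converts nitro into amine and spares the styrene and the aryl silyl ethers.

**Assembly, ring closure and deprotection**

Step 23
Reactants: 14 5-{[(3R,4R,5S,Z)-3,5-bis(tert-butyldimethylsilyloxy)-7-iodo-4,6-dimethylhept-6-en-1-yl]sulfonyl}-1-phenyl-1H-tetrazole; 22 methyl (3R,4E,6E)-3-methoxy-8-oxoocta-4,6-dienoate
Product: 30 methyl (3R,4E,6E,8E,11R,12R,13S,14Z)-11,13-bis(tert-butyldimethylsilyloxy)-15-iodo-3-methoxy-12,14-dimethylpentadeca-4,6,8,14-tetraenoate, via potassium sulfonyl carbanion 29 (not isolated)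
Conditions: 14, KN(SiMe3)2, DME, −60 °C; then 22, −60 °C to rt; aq NH4Cl
Reagents that add atoms: none
Why: Julia–Kocienski olefination (carbanion addition, Smiles rearrangement, then loss of SO2 and tetrazolone) with a potassium base in DME should form the C8=C9 alkene E, and the premetalated sulfone adds to the aldehyde faster than it deprotonates the ester or C3.

Step 24
Reactants: 30 methyl (3R,4E,6E,8E,11R,12R,13S,14Z)-11,13-bis(tert-butyldimethylsilyloxy)-15-iodo-3-methoxy-12,14-dimethylpentadeca-4,6,8,14-tetraenoate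
Product: 31 (3R,4E,6E,8E,11R,12R,13S,14Z)-11,13-bis(tert-butyldimethylsilyloxy)-15-iodo-3-methoxy-12,14-dimethylpentadeca-4,6,8,14-tetraenoic acid
Conditions: Me3SnOH (8 equiv), ClCH2CH2Cl, 70 °C, dark; cold 0.05 M HCl wash
Reagents that add atoms: trimethyltin hydroxide, C[Sn](C)(C)O
Why: Tin hydroxide cleaves the methyl ester under nearly neutral conditions, which avoids the enolate that would expel the C3 methoxide into conjugation with the triene.

Step 25
Reactants: 31 (3R,4E,6E,8E,11R,12R,13S,14Z)-11,13-bis(tert-butyldimethylsilyloxy)-15-iodo-3-methoxy-12,14-dimethylpentadeca-4,6,8,14-tetraenoic acid; 28 3-ethenyl-2,5-bis(triisopropylsilyloxy)aniline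
Product: 33 (3R,4E,6E,8E,11R,12R,13S,14Z)-N-[3-ethenyl-2,5-bis(triisopropylsilyloxy)phenyl]-11,13-bis(tert-butyldimethylsilyloxy)-15-iodo-3-methoxy-12,14-dimethylpentadeca-4,6,8,14-tetraenamide, via acid chloride 32 (not isolated)
Conditions: 1-chloro-N,N,2-trimethylprop-1-en-1-amine, CH2Cl2, 0 °C; then 28, pyridine, 0 °C to rt
Reagents that add atoms: none
Why: The α-chloroenamine forms the acid chloride without releasing HCl, and an acid chloride is reactive enough to acylate the aniline hindered by its ortho silyloxy group.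

Step 26
Reactants: 33 (3R,4E,6E,8E,11R,12R,13S,14Z)-N-[3-ethenyl-2,5-bis(triisopropylsilyloxy)phenyl]-11,13-bis(tert-butyldimethylsilyloxy)-15-iodo-3-methoxy-12,14-dimethylpentadeca-4,6,8,14-tetraenamide
Product: 35 fully silylated 21-membered macrolactam (3R,11R,12R,13S; 4E,6E,8E,14Z; TBS on O11 and O13; TIPS on O20 and O23), via B-alkyl-9-BBN borane 34 (not isolated)
Conditions: 9-BBN dimer (3 equiv B–H), THF, 0 °C to rt; H2O; then slow addition to Pd(dppf)Cl2·CH2Cl2 (20 mol %), AsPh3 (40 mol %), Cs2CO3 (5 equiv), DMF/THF/H2O, rt, about 1 mM, degassed, dark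
Reagents that add atoms: none
Why: 9-BBN adds across the terminal aryl alkene with boron on C16, giving a primary alkylborane; zerovalent palladium then inserts into the C15–I bond with retention, the carbonate-activated borate transfers the C16 alkyl group to divalent palladium, and reductive elimination forms C15–C16. The closest known reaction type is the intramolecular B-alkyl Suzuki–Miyaura macrocyclisation of an alkenyl iodide with a 9-BBN alkylborane. The 21-membered ring is closed at the metal by this sp3–sp2 reductive elimination, under slow addition and high dilution so that ring closure outruns oligomerisation. No stereocenter is formed, and the Z C14=C15 geometry is carried over unchanged from the iodide. The step needs hydroboration of the vinyl group alone, which the bulk of 9-BBN should secure because a monosubstituted alkene reacts far faster than the trans-disubstituted conjugated triene or the trisubstituted iodoalkene. The wide-bite-angle dppf ligand with AsPh3 should make reductive elimination faster than β-hydride loss from the C17 benzylic hydrogens.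

Step 27
Reactants: 35 fully silylated 21-membered macrolactam
Product: 36 CNP0544229.3 (target)
Conditions: HF·pyridine, pyridine, THF, 0 °C to rt, under argon; work-up with degassed solvents
Reagents that add atoms: none
Why: Buffered fluoride removes the two aryl TIPS and two secondary TBS ethers in one operation without ionising the allylic C3 methyl ether or the C13 allylic alcohol, and oxygen is excluded to keep the hydroquinone reduced.

**Compound list**

1 | prop-2-yn-1-ol | C#CCO | starting material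
2 | 4-methyl-2,5-dihydro-1,2-oxamagnesole (cyclic alkenylmagnesium alkoxide) | CC1=C[Mg]OC1 | intermediate
3 | (Z)-3-iodo-2-methylprop-2-en-1-ol | OC/C(C)=C\I | intermediate
4 | (Z)-3-iodo-2-methylprop-2-enal | O=C/C(C)=C\I | intermediate
5 | (S)-4-benzyl-3-propanoyloxazolidin-2-one | CCC(=O)N1[C@@H](Cc2ccccc2)COC1=O | starting material
6 | Z dibutylboron enolate of 5 | C/C=C(\OB(CCCC)CCCC)N1[C@@H](Cc2ccccc2)COC1=O | intermediate
7 | (S)-4-benzyl-3-[(2S,3S,Z)-3-hydroxy-5-iodo-2,4-dimethylpent-4-enoyl]oxazolidin-2-one | O=C([C@@H](C)[C@H](O)/C(C)=C\I)N1[C@@H](Cc2ccccc2)COC1=O | intermediate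
8 | (2S,3S,Z)-3-hydroxy-5-iodo-N-methoxy-N,2,4-trimethylpent-4-enamide | CON(C)C(=O)[C@@H](C)[C@H](O)/C(C)=C\I | intermediate
9 | ethyl (4S,5S,Z)-5-hydroxy-7-iodo-4,6-dimethyl-3-oxohept-6-enoate | CCOC(=O)CC(=O)[C@@H](C)[C@H](O)/C(C)=C\I | intermediate
10 | ethyl (3R,4R,5S,Z)-3,5-dihydroxy-7-iodo-4,6-dimethylhept-6-enoate | CCOC(=O)C[C@@H](O)[C@@H](C)[C@H](O)/C(C)=C\I | intermediate
11 | ethyl (3R,4R,5S,Z)-3,5-bis(tert-butyldimethylsilyloxy)-7-iodo-4,6-dimethylhept-6-enoate | CCOC(=O)C[C@@H](O[Si](C)(C)C(C)(C)C)[C@@H](C)[C@H](O[Si](C)(C)C(C)(C)C)/C(C)=C\I | intermediate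
12 | (3R,4R,5S,Z)-3,5-bis(tert-butyldimethylsilyloxy)-7-iodo-4,6-dimethylhept-6-en-1-ol | OCC[C@@H](O[Si](C)(C)C(C)(C)C)[C@@H](C)[C@H](O[Si](C)(C)C(C)(C)C)/C(C)=C\I | intermediate
13 | 5-{[(3R,4R,5S,Z)-3,5-bis(tert-butyldimethylsilyloxy)-7-iodo-4,6-dimethylhept-6-en-1-yl]sulfanyl}-1-phenyl-1H-tetrazole | c1ccccc1-n1nnnc1SCC[C@@H](O[Si](C)(C)C(C)(C)C)[C@@H](C)[C@H](O[Si](C)(C)C(C)(C)C)/C(C)=C\I | intermediate
14 | 5-{[(3R,4R,5S,Z)-3,5-bis(tert-butyldimethylsilyloxy)-7-iodo-4,6-dimethylhept-6-en-1-yl]sulfonyl}-1-phenyl-1H-tetrazole | O=S(=O)(CC[C@@H](O[Si](C)(C)C(C)(C)C)[C@@H](C)[C@H](O[Si](C)(C)C(C)(C)C)/C(C)=C\I)c1nnnn1-c1ccccc1 | intermediate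
15 | dimethyl (R)-malate | COC(=O)C[C@@H](O)C(=O)OC | starting material
16 | methyl (R)-3,4-dihydroxybutanoate | COC(=O)C[C@@H](O)CO | intermediate
17 | methyl (R)-4-(tert-butyldimethylsilyloxy)-3-hydroxybutanoate | COC(=O)C[C@@H](O)CO[Si](C)(C)C(C)(C)C | intermediate
18 | methyl (R)-4-(tert-butyldimethylsilyloxy)-3-methoxybutanoate | COC(=O)C[C@@H](OC)CO[Si](C)(C)C(C)(C)C | intermediate
19 | methyl (R)-4-hydroxy-3-methoxybutanoate | COC(=O)C[C@@H](OC)CO | intermediate
20 | methyl (R)-3-methoxy-4-oxobutanoate | COC(=O)C[C@@H](OC)C=O | intermediate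
21 | methyl (3R,4E)-3-methoxy-6-oxohex-4-enoate | COC(=O)C[C@@H](OC)/C=C/C=O | intermediate
22 | methyl (3R,4E,6E)-3-methoxy-8-oxoocta-4,6-dienoate | COC(=O)C[C@@H](OC)/C=C/C=C/C=O | intermediate
23 | 2-hydroxy-5-methoxy-3-nitrobenzaldehyde | COc1cc(C=O)c(O)c([N+](=O)[O-])c1 | starting material
24 | 2,5-dihydroxy-3-nitrobenzaldehyde | O=Cc1cc(O)cc([N+](=O)[O-])c1O | intermediate
25 | 2-hydroxy-3-nitro-5-(triisopropylsilyloxy)benzaldehyde | O=Cc1cc(O[Si](C(C)C)(C(C)C)C(C)C)cc([N+](=O)[O-])c1O | intermediate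
26 | 2-ethenyl-6-nitro-4-(triisopropylsilyloxy)phenol | C=Cc1cc(O[Si](C(C)C)(C(C)C)C(C)C)cc([N+](=O)[O-])c1O | intermediate
27 | 1-ethenyl-3-nitro-2,5-bis(triisopropylsilyloxy)benzene | C=Cc1cc(O[Si](C(C)C)(C(C)C)C(C)C)cc([N+](=O)[O-])c1O[Si](C(C)C)(C(C)C)C(C)C | intermediate
28 | 3-ethenyl-2,5-bis(triisopropylsilyloxy)aniline | C=Cc1cc(O[Si](C(C)C)(C(C)C)C(C)C)cc(N)c1O[Si](C(C)C)(C(C)C)C(C)C | intermediate
29 | potassium salt of sulfone 14 metalated at C9 | [K+].O=S(=O)([CH-]C[C@@H](O[Si](C)(C)C(C)(C)C)[C@@H](C)[C@H](O[Si](C)(C)C(C)(C)C)/C(C)=C\I)c1nnnn1-c1ccccc1 | intermediate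
30 | methyl (3R,4E,6E,8E,11R,12R,13S,14Z)-11,13-bis(tert-butyldimethylsilyloxy)-15-iodo-3-methoxy-12,14-dimethylpentadeca-4,6,8,14-tetraenoate | COC(=O)C[C@@H](OC)/C=C/C=C/C=C/C[C@@H](O[Si](C)(C)C(C)(C)C)[C@@H](C)[C@H](O[Si](C)(C)C(C)(C)C)/C(C)=C\I | intermediate
31 | (3R,4E,6E,8E,11R,12R,13S,14Z)-11,13-bis(tert-butyldimethylsilyloxy)-15-iodo-3-methoxy-12,14-dimethylpentadeca-4,6,8,14-tetraenoic acid | OC(=O)C[C@@H](OC)/C=C/C=C/C=C/C[C@@H](O[Si](C)(C)C(C)(C)C)[C@@H](C)[C@H](O[Si](C)(C)C(C)(C)C)/C(C)=C\I | intermediate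
32 | acid chloride of 31 | ClC(=O)C[C@@H](OC)/C=C/C=C/C=C/C[C@@H](O[Si](C)(C)C(C)(C)C)[C@@H](C)[C@H](O[Si](C)(C)C(C)(C)C)/C(C)=C\I | intermediate
33 | seco anilide: (3R,4E,6E,8E,11R,12R,13S,14Z)-N-[3-ethenyl-2,5-bis(triisopropylsilyloxy)phenyl]-11,13-bis(tert-butyldimethylsilyloxy)-15-iodo-3-methoxy-12,14-dimethylpentadeca-4,6,8,14-tetraenamide | C=Cc1cc(O[Si](C(C)C)(C(C)C)C(C)C)cc(NC(=O)C[C@@H](OC)/C=C/C=C/C=C/C[C@@H](O[Si](C)(C)C(C)(C)C)[C@@H](C)[C@H](O[Si](C)(C)C(C)(C)C)/C(C)=C\I)c1O[Si](C(C)C)(C(C)C)C(C)C | intermediate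
34 | B-alkyl-9-BBN borane from 33 (boron on C16) | B1(CCc2cc(O[Si](C(C)C)(C(C)C)C(C)C)cc(NC(=O)C[C@@H](OC)/C=C/C=C/C=C/C[C@@H](O[Si](C)(C)C(C)(C)C)[C@@H](C)[C@H](O[Si](C)(C)C(C)(C)C)/C(C)=C\I)c2O[Si](C(C)C)(C(C)C)C(C)C)C3CCCC1CCC3 | intermediate
35 | fully silylated 21-membered macrolactam (3R,11R,12R,13S; 4E,6E,8E,14Z) | CO[C@H]1/C=C/C=C/C=C/C[C@@H](O[Si](C)(C)C(C)(C)C)[C@@H](C)[C@H](O[Si](C)(C)C(C)(C)C)/C(C)=C\CCc2cc(O[Si](C(C)C)(C(C)C)C(C)C)cc(c2O[Si](C(C)C)(C(C)C)C(C)C)NC(=O)C1 | intermediate
36 | CNP0544229.3 | CO[C@H]1/C=C/C=C/C=C/C[C@@H](O)[C@@H](C)[C@H](O)/C(C)=C\CCc2cc(O)cc(c2O)NC(=O)C1 | target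

**Step count and risks**

Total step count: 27. Longest linear sequence: 15 steps (steps 1 to 10, then 23 to 27).

Steps most likely to fail:

1. Step 26 (macrocyclising B-alkyl Suzuki coupling). Intermolecular coupling may outrun ring closure and give oligomers. Hydroboration may be slowed by the ortho silyloxy group and stray onto the triene. β-Hydride loss or protodeboronation may return vinyl or ethyl arene. The carbonate base may strip aryl silyl ethers early, which is harmless to the end product only while oxygen is excluded.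
Fallback: the same C15–C16 bond is formed intermolecularly and the ring is closed at the amide instead. The fallback sets out from 28 and 30. Aniline 28 is hydroborated with 9-BBN to 3-[2-(9-borabicyclo[3.3.1]nonan-9-yl)ethyl]-2,5-bis(triisopropylsilyloxy)aniline F1. F1 is coupled with iodide 30 under Pd(dppf)Cl2, AsPh3 and Cs2CO3 at normal concentration to give the seco amino methyl ester F2. Me3SnOH hydrolysis gives the seco amino acid F3. Macrolactamisation at high dilution with bis(2-oxo-3-oxazolidinyl)phosphinic chloride and iPr2NEt in warm toluene comes back to the route at 35.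

2. Step 23 (Julia–Kocienski union). E selectivity at C8=C9 may erode with a conjugated aldehyde. The basic carbanion may instead enolise the dienal at C3 or at the ester, with loss of methoxide.
Fallback: the connective olefination is moved to C4=C5 so that the east partner acts only as an electrophile. The fallback sets out from 12 and 20.
- Dess–Martin oxidation of 12 gives (3R,4R,5S,Z)-3,5-bis(tert-butyldimethylsilyloxy)-7-iodo-4,6-dimethylhept-6-enal F4.
- Horner–Wadsworth–Emmons reaction of F4 with triethyl 4-phosphonocrotonate and LiN(SiMe3)2 gives the ethyl (2E,4E)-dienoate F5.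
- iBu2AlH reduces F5 to the dienol F6.
- CBr4 and PPh3 convert F6 into the dienyl bromide F7.
- Arbuzov reaction of F7 with P(OEt)3 gives the diethyl dienylphosphonate F8.
- The lithium anion of F8 (LiN(SiMe3)2, THF, −78 °C) is condensed with aldehyde 20 and comes back to the route at 30. Steps 16 and 17 are then not needed.

3. Step 17 (second Wittig homologation). The dienal product competes with the enal for the same ylide, so over-homologation to the trienal and incomplete conversion may occur together, and the heating needed may lower the E content.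
Fallback: a masked two-carbon ylide that cannot react twice is used. The fallback sets out from 21. Wittig reaction with the ylide from (1,3-dioxolan-2-ylmethyl)triphenylphosphonium bromide and KOtBu gives methyl (3R,4E)-7-(1,3-dioxolan-2-yl)-3-methoxyhepta-4,6-dienoate F9 as a mixture at the new alkene. Mild aqueous acid (pyridinium tosylate in wet acetone, with a trace of iodine if needed) hydrolyses the acetal and equilibrates the new enal to E, coming back to the route at 22.

**Further compounds**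

F1 | step 26 | 3-[2-(9-borabicyclo[3.3.1]nonan-9-yl)ethyl]-2,5-bis(triisopropylsilyloxy)aniline | Nc1cc(O[Si](C(C)C)(C(C)C)C(C)C)cc(CCB2C3CCCC2CCC3)c1O[Si](C(C)C)(C(C)C)C(C)C
F2 | step 26 | seco amino methyl ester (C15–C16 formed, N–C1 open) | COC(=O)C[C@@H](OC)/C=C/C=C/C=C/C[C@@H](O[Si](C)(C)C(C)(C)C)[C@@H](C)[C@H](O[Si](C)(C)C(C)(C)C)/C(C)=C\CCc1cc(O[Si](C(C)C)(C(C)C)C(C)C)cc(N)c1O[Si](C(C)C)(C(C)C)C(C)C
F3 | step 26 | seco amino acid | OC(=O)C[C@@H](OC)/C=C/C=C/C=C/C[C@@H](O[Si](C)(C)C(C)(C)C)[C@@H](C)[C@H](O[Si](C)(C)C(C)(C)C)/C(C)=C\CCc1cc(O[Si](C(C)C)(C(C)C)C(C)C)cc(N)c1O[Si](C(C)C)(C(C)C)C(C)C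
F4 | step 23 | (3R,4R,5S,Z)-3,5-bis(tert-butyldimethylsilyloxy)-7-iodo-4,6-dimethylhept-6-enal | O=CC[C@@H](O[Si](C)(C)C(C)(C)C)[C@@H](C)[C@H](O[Si](C)(C)C(C)(C)C)/C(C)=C\I
F5 | step 23 | ethyl (2E,4E,7R,8R,9S,10Z)-7,9-bis(tert-butyldimethylsilyloxy)-11-iodo-8,10-dimethylundeca-2,4,10-trienoate | CCOC(=O)/C=C/C=C/C[C@@H](O[Si](C)(C)C(C)(C)C)[C@@H](C)[C@H](O[Si](C)(C)C(C)(C)C)/C(C)=C\I
F6 | step 23 | (2E,4E,7R,8R,9S,10Z)-7,9-bis(tert-butyldimethylsilyloxy)-11-iodo-8,10-dimethylundeca-2,4,10-trien-1-ol | OC/C=C/C=C/C[C@@H](O[Si](C)(C)C(C)(C)C)[C@@H](C)[C@H](O[Si](C)(C)C(C)(C)C)/C(C)=C\I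
F7 | step 23 | (2E,4E,7R,8R,9S,10Z)-1-bromo-7,9-bis(tert-butyldimethylsilyloxy)-11-iodo-8,10-dimethylundeca-2,4,10-triene | BrC/C=C/C=C/C[C@@H](O[Si](C)(C)C(C)(C)C)[C@@H](C)[C@H](O[Si](C)(C)C(C)(C)C)/C(C)=C\I
F8 | step 23 | diethyl [(2E,4E,7R,8R,9S,10Z)-7,9-bis(tert-butyldimethylsilyloxy)-11-iodo-8,10-dimethylundeca-2,4,10-trien-1-yl]phosphonate | CCOP(=O)(OCC)C/C=C/C=C/C[C@@H](O[Si](C)(C)C(C)(C)C)[C@@H](C)[C@H](O[Si](C)(C)C(C)(C)C)/C(C)=C\I
F9 | step 17 | methyl (3R,4E)-7-(1,3-dioxolan-2-yl)-3-methoxyhepta-4,6-dienoate (mixture at C6=C7) | COC(=O)C[C@@H](OC)/C=C/C=CC1OCCO1
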